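**Retrosynthetic overview**
- The C3=C4 (E) alkene of the nonenoic acid chain is cut by cross-metathesis into a 3-acyl-dihydropyranone carrying a terminal allyl group and a 2-propenyl-substituted carboxylic acid; propene is lost.
- The acyl-pyranone is cut at the ring C3–acyl bond into (4R)-4-methylhept-6-enoic acid (from (R)-citronellal) and (6R)-4-hydroxy-6-methyl-5,6-dihydropyran-2-one.
- The pyranone is the only ring; it is closed first, by lactonisation of the Claisen adduct of methyl (R)-3-hydroxybutanoate and tert-butyl acetate, before any fragment union.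
- Key step: the acid α-stereocentre and its C–C bond to the future carboxyl carbon come from a [2,3]-Wittig–Still rearrangement of a (Z)-allylic stannylmethyl ether, with 1,3-chirality transfer from the carbinol of (S)-but-3-yn-2-ol.
- The (S)-2-methylbutyl group is bought as (S)-1-iodo-2-methylbutane.

Assumption: (S)-but-3-yn-2-ol and (S)-1-iodo-2-methylbutane (the iodide of fusel-oil (S)-2-methylbutan-1-ol) are taken as catalogue materials, and the target is drawn as the 4-hydroxy enol tautomer of the given SMILES.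

**Route**

Step 1
Reactants: 1 (2S)-but-3-yn-2-ol; 2 (2S)-1-iodo-2-methylbutane
Product: 4 (2S,6S)-6-methyloct-3-yn-2-ol, via dilithiated butynol 3 (not isolated)
Conditions: n-BuLi (2.2 equiv), THF, −78 → 0 °C; then 2, DMPU, 0 °C → rt; H2O
Reagents that add atoms: none
Why: Acetylide alkylation (SN2 of the C,O-dianion at the primary iodide, carbon being far more nucleophilic than the lithium alkoxide); neither purchased stereocentre is at a reacting carbon, so both are carried through.

Step 2
Reactants: 4 (2S,6S)-6-methyloct-3-yn-2-ol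
Product: 5 (2S,3Z,6S)-6-methyloct-3-en-2-ol
Conditions: H2 (1 atm), Pd/CaCO3 poisoned with Pb(OAc)2 (Lindlar catalyst), quinoline, EtOAc, rt
Reagents that add atoms: none
Why: Lindlar semi-hydrogenation adds H2 syn on the poisoned surface and stops at the Z-alkene, the geometry needed for clean chirality transfer in step 4.

Step 3
Reactants: 5 (2S,3Z,6S)-6-methyloct-3-en-2-ol
Product: 6 tributyl({[(2S,3Z,6S)-6-methyloct-3-en-2-yl]oxy}methyl)stannane
Conditions: KH, THF, 0 °C; then Bu3SnCH2I, rt
Reagents that add atoms: tributyl(iodomethyl)stannane, CCCC[Sn](CCCC)(CCCC)CI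
Why: Williamson etherification of the potassium alkoxide with the very SN2-reactive α-stannyl iodide; the C–O stereocentre is not touched.

Step 4
Reactants: 6 tributyl({[(2S,3Z,6S)-6-methyloct-3-en-2-yl]oxy}methyl)stannane
Product: 8 (2S,4S)-4-methyl-2-[(1E)-prop-1-en-1-yl]hexan-1-ol, via alkoxymethyllithium 7 (not isolated)
Conditions: n-BuLi (1.3 equiv), THF, −78 °C; then H2O
Reagents that add atoms: none
Why: Tin–lithium exchange triggers the [2,3]-Wittig–Still sigmatropic rearrangement; the Z-alkene forces the carbinol methyl exo in the five-membered envelope transition state (A(1,3) strain), so suprafacial C–C bond formation transfers the (S)-carbinol configuration to the new (2S) centre and gives only the E-propenyl group.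

Step 5
Reactants: 8 (2S,4S)-4-methyl-2-[(1E)-prop-1-en-1-yl]hexan-1-ol
Product: 10 (2S,4S)-4-methyl-2-[(1E)-prop-1-en-1-yl]hexanoic acid, via aldehyde 9 (not isolated)
Conditions: TEMPO (20 mol %), PhI(OAc)2 (2.2 equiv), MeCN/H2O 1:1, 0 °C → rt
Reagents that add atoms: water, O
Why: Oxoammonium (TEMPO/PhI(OAc)2) oxidation takes the primary alcohol through the aldehyde hydrate to the acid under near-neutral conditions, fast enough that the α-centre is not epimerised and the β,γ-alkene does not move into conjugation.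

Step 6
Reactants: 11 (R)-citronellal, (3R)-3,7-dimethyloct-6-enal
Product: 12 (4R)-4,8-dimethylnona-1,7-diene
Conditions: Ph3PCH3Br, KOtBu, THF, 0 °C → rt
Reagents that add atoms: methyltriphenylphosphonium bromide, C[P+](c1ccccc1)(c1ccccc1)c1ccccc1.[Br-]
Why: Wittig methylenation of the aldehyde; the methyl stereocentre is β to the carbonyl and cannot epimerise.

Step 7
Reactants: 12 (4R)-4,8-dimethylnona-1,7-diene
Product: 14 (4R)-4-methylhept-6-enoic acid, via ozonide 13 (not isolated)
Conditions: O3 (1.0 equiv, Sudan Red 7B end point), acetone, −78 °C; then Jones reagent (CrO3, H2SO4, H2O), 0 °C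
Reagents that add atoms: ozone, [O-][O+]=O; water, O
Why: Chemoselective ozonolysis of the electron-rich trisubstituted alkene (much faster than the monosubstituted one) followed by oxidative Jones work-up of the ozonide gives the acid and acetone, leaving the terminal alkene.

Step 8
Reactants: 15 methyl (3R)-3-hydroxybutanoate; 16 tert-butyl acetate
Product: 18 tert-butyl (5R)-5-hydroxy-3-oxohexanoate, via lithium enolate of tert-butyl acetate 17 (not isolated)
Conditions: LDA (3.5 equiv), 16 (3.5 equiv), THF, −78 °C; then 15, −78 → −40 °C; aq HCl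
Reagents that add atoms: none
Why: Crossed Claisen condensation: excess enolate first deprotonates the hydroxyl, then acylates on the methyl ester, and the product is protected in the flask as its enolate; the carbinol centre is untouched.

Step 9
Reactants: 18 tert-butyl (5R)-5-hydroxy-3-oxohexanoate
Product: 20 (6R)-4-hydroxy-6-methyl-5,6-dihydro-2H-pyran-2-one, via hydroxy keto acid 19 (not isolated)
Conditions: TFA/CH2Cl2 1:4, 0 °C → rt
Reagents that add atoms: none
Why: Acidolysis of the tert-butyl ester and fast six-membered lactonisation (quicker than decarboxylation) give the β-keto-δ-lactone, which enolises; the C–O bond at the stereocentre is not broken, so it stays (R).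

Step 10
Reactants: 14 (4R)-4-methylhept-6-enoic acid; 20 (6R)-4-hydroxy-6-methyl-5,6-dihydro-2H-pyran-2-one
Product: 22 (6R)-4-hydroxy-6-methyl-3-[(4R)-4-methylhept-6-enoyl]-5,6-dihydro-2H-pyran-2-one, via enol ester 21 (not isolated)
Conditions: DCC (1.2 equiv), DMAP (1.2 equiv), CH2Cl2, 0 °C → rt, 24 h
Reagents that add atoms: none
Why: Carbodiimide O-acylation of the enol followed by DMAP-mediated O→C acyl migration (Fries-type) gives the thermodynamically favoured, hydrogen-bonded 3-acyl tricarbonyl.

Step 11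
Reactants: 10 (2S,4S)-4-methyl-2-[(1E)-prop-1-en-1-yl]hexanoic acid; 22 (6R)-4-hydroxy-6-methyl-3-[(4R)-4-methylhept-6-enoyl]-5,6-dihydro-2H-pyran-2-one
Product: 23 (2S,3E,6R)-9-[(6R)-4-hydroxy-6-methyl-2-oxo-5,6-dihydro-2H-pyran-3-yl]-6-methyl-2-[(2S)-2-methylbutyl]-9-oxonon-3-enoic acid (target)
Conditions: 22 (2 equiv), RuCl2(H2IMes)(=CH-C6H4-2-OiPr) (second-generation Hoveyda–Grubbs catalyst, 10 mol %), 1,4-benzoquinone (20 mol %), CH2Cl2, 40 °C, Ar sparge
Reagents that add atoms: none
Why: Olefin cross-metathesis between the unhindered terminal alkene and the α-branched propenyl partner, driven by loss of propene, with the branched allylic centre favouring the E-alkene; benzoquinone suppresses alkene migration and no stereocentre is touched.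

**Compound list**
1 | (2S)-but-3-yn-2-ol | C[C@H](O)C#C | starting material
2 | (2S)-1-iodo-2-methylbutane | CC[C@H](C)CI | starting material
3 | dilithiated (2S)-but-3-yn-2-ol (alkoxide/acetylide, not isolated) | C[C@H](O[Li])C#C[Li] | intermediate
4 | (2S,6S)-6-methyloct-3-yn-2-ol | CC[C@H](C)CC#C[C@H](C)O | intermediate
5 | (2S,3Z,6S)-6-methyloct-3-en-2-ol | CC[C@H](C)C/C=C\[C@H](C)O | intermediate
6 | tributyl({[(2S,3Z,6S)-6-methyloct-3-en-2-yl]oxy}methyl)stannane | CC[C@H](C)C/C=C\[C@H](C)OC[Sn](CCCC)(CCCC)CCCC | intermediate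
7 | {[(2S,3Z,6S)-6-methyloct-3-en-2-yl]oxy}methyllithium (not isolated) | CC[C@H](C)C/C=C\[C@H](C)OC[Li] | intermediate
8 | (2S,4S)-4-methyl-2-[(1E)-prop-1-en-1-yl]hexan-1-ol | CC[C@H](C)C[C@@H](/C=C/C)CO | intermediate
9 | (2S,4S)-4-methyl-2-[(1E)-prop-1-en-1-yl]hexanal (not isolated) | CC[C@H](C)C[C@@H](/C=C/C)C=O | intermediate
10 | (2S,4S)-4-methyl-2-[(1E)-prop-1-en-1-yl]hexanoic acid | CC[C@H](C)C[C@@H](/C=C/C)C(=O)O | intermediate
11 | (R)-citronellal, (3R)-3,7-dimethyloct-6-enal | O=CC[C@H](C)CCC=C(C)C | starting material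
12 | (4R)-4,8-dimethylnona-1,7-diene | C=CC[C@H](C)CCC=C(C)C | intermediate
13 | 3,3-dimethyl-5-[(3R)-3-methylhex-5-en-1-yl]-1,2,4-trioxolane (ozonide, not isolated, epimers at the ring carbon) | C=CC[C@H](C)CCC1OOC(C)(C)O1 | intermediate
14 | (4R)-4-methylhept-6-enoic acid | C=CC[C@H](C)CCC(=O)O | intermediate
15 | methyl (3R)-3-hydroxybutanoate | C[C@@H](O)CC(=O)OC | starting material
16 | tert-butyl acetate | CC(=O)OC(C)(C)C | starting material
17 | lithium enolate of tert-butyl acetate (not isolated) | C=C(O[Li])OC(C)(C)C | intermediate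
18 | tert-butyl (5R)-5-hydroxy-3-oxohexanoate | C[C@@H](O)CC(=O)CC(=O)OC(C)(C)C | intermediate
19 | (5R)-5-hydroxy-3-oxohexanoic acid (not isolated) | C[C@@H](O)CC(=O)CC(=O)O | intermediate
20 | (6R)-4-hydroxy-6-methyl-5,6-dihydro-2H-pyran-2-one | C[C@@H]1CC(O)=CC(=O)O1 | intermediate
21 | (6R)-6-methyl-2-oxo-5,6-dihydro-2H-pyran-4-yl (4R)-4-methylhept-6-enoate (not isolated) | C=CC[C@H](C)CCC(=O)OC1=CC(=O)O[C@H](C)C1 | intermediate
22 | (6R)-4-hydroxy-6-methyl-3-[(4R)-4-methylhept-6-enoyl]-5,6-dihydro-2H-pyran-2-one | C=CC[C@H](C)CCC(=O)C1=C(O)C[C@@H](C)OC1=O | intermediate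
23 | (2S,3E,6R)-9-[(6R)-4-hydroxy-6-methyl-2-oxo-5,6-dihydro-2H-pyran-3-yl]-6-methyl-2-[(2S)-2-methylbutyl]-9-oxonon-3-enoic acid | CC[C@H](C)C[C@@H](/C=C/C[C@H](C)CCC(=O)C1=C(O)C[C@@H](C)OC1=O)C(=O)O | target

**Totals**
Total step count: 11. Longest linear sequence: 6 (steps 1, 2, 3, 4, 5, 11).

**Three steps most likely to fail, with fallbacks**

Step 1 (acetylide alkylation with a β-branched primary iodide: slow SN2, possible elimination or O-alkylation). The fallback replaces the SN2 by a stereoretentive sp2–sp3 cross-coupling. It sets out from 1 and 2 and comes back to the route at 5, skipping 4. Compound 1 is iodinated at the alkyne terminus (N-iodosuccinimide, AgNO3 cat., acetone) to (2S)-4-iodobut-3-yn-2-ol F1. Diimide reduction (2-nitrobenzenesulfonyl hydrazide, Et3N) gives (2S,3Z)-4-iodobut-3-en-2-ol F2. Separately, 2 is converted with Zn dust and LiCl in THF into [(2S)-2-methylbutyl]zinc iodide F3. Negishi coupling of F2 with excess F3, catalysed by Pd(PPh3)4 (zerovalent palladium) in THF, gives the Z-allylic alcohol 5 with retention of alkene geometry.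

Step 7 (ozone must discriminate the trisubstituted from the terminal alkene; over-ozonolysis destroys the allyl group). The fallback separates selectivity from cleavage. It sets out from 12 and comes back at 14. mCPBA (1.0 equiv, CH2Cl2, 0 °C) epoxidises only the trisubstituted alkene to 2,2-dimethyl-3-[(3R)-3-methylhex-5-en-1-yl]oxirane F4. H5IO6 in THF/H2O cleaves F4 to (4R)-4-methylhept-6-enal F5 and acetone. Pinnick oxidation (NaClO2, NaH2PO4, 2-methylbut-2-ene, t-BuOH/H2O) then gives 14.

Step 11 (metathesis in the presence of a free acid and a chelating, acidic tricarbonyl; E/Z control; alkene migration). The fallback runs the metathesis before the tricarbonyl exists and masks the hindered acid. It sets out from 10, uses 14 and 20, and comes back at 23. Acid 10 is esterified with tert-butyl 2,2,2-trichloroacetimidate (BF3·OEt2 cat.) to tert-butyl (2S,4S)-4-methyl-2-[(1E)-prop-1-en-1-yl]hexanoate F6. Cross-metathesis of F6 with excess 14, using RuCl2(H2IMes)(PCy3)(=CHPh) (second-generation Grubbs catalyst) in CH2Cl2 at 40 °C, gives (4R,6E,8S,10S)-8-(tert-butoxycarbonyl)-4,10-dimethyldodec-6-enoic acid F7. DCC/DMAP acylation of 20 with F7, as in step 10, gives the tert-butyl ester of the target F8. TFA/CH2Cl2 then releases 23.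

**Further compounds**
F1 | step 1 | (2S)-4-iodobut-3-yn-2-ol | C[C@H](O)C#CI
F2 | step 1 | (2S,3Z)-4-iodobut-3-en-2-ol | C[C@H](O)/C=C\I
F3 | step 1 | [(2S)-2-methylbutyl]zinc iodide | CC[C@H](C)C[Zn]I
F4 | step 7 | 2,2-dimethyl-3-[(3R)-3-methylhex-5-en-1-yl]oxirane | C=CC[C@H](C)CCC1OC1(C)C
F5 | step 7 | (4R)-4-methylhept-6-enal | C=CC[C@H](C)CCC=O
F6 | step 11 | tert-butyl (2S,4S)-4-methyl-2-[(1E)-prop-1-en-1-yl]hexanoate | CC[C@H](C)C[C@@H](/C=C/C)C(=O)OC(C)(C)C
F7 | step 11 | (4R,6E,8S,10S)-8-(tert-butoxycarbonyl)-4,10-dimethyldodec-6-enoic acid | CC[C@H](C)C[C@@H](/C=C/C[C@H](C)CCC(=O)O)C(=O)OC(C)(C)C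
F8 | step 11 | tert-butyl (2S,3E,6R)-9-[(6R)-4-hydroxy-6-methyl-2-oxo-5,6-dihydro-2H-pyran-3-yl]-6-methyl-2-[(2S)-2-methylbutyl]-9-oxonon-3-enoate | CC[C@H](C)C[C@@H](/C=C/C[C@H](C)CCC(=O)C1=C(O)C[C@@H](C)OC1=O)C(=O)OC(C)(C)C
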